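**Retrosynthetic overview**

1. The target is the trans-(2R,3S) α-methylene-γ-lactone diacid. Its exocyclic C3=CH2 comes from decarboxylative methylenation (HCHO) of the C3-carboxy lactone, which comes from Stiles carboxylation of the trans lactone diacid.
2. The trans lactone diacid comes from ester epimerisation and hydrolysis of a lactone ester, formed by γ-lactonisation of an (R)-β-hydroxy diester. That diester comes from Ru–(R)-BINAP hydrogenation of a 2-acylsuccinate (sets C5; C4 follows by equilibration).
3. Key disconnection C4–C5: an acyl radical adds to dimethyl fumarate (Giese addition). The radical is released from one of the two identical carboxyl groups of hexadecanedioic acid by photoredox/phosphine deoxygenation, so the symmetric chain is desymmetrised and joined to the C4 unit in one step.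
4. Hexadecanedioic acid comes from a C6 di-Grignard and two C5 bromo acid units (Cu-catalysed sp3–sp3 coupling).
5. Ring order: the only ring, the γ-lactone, is closed after the radical step (in step 3); the exocyclic alkene is introduced last.

Assumption: the two methyl esters of commercial dimethyl fumarate are treated as carboxyl protecting groups of fumaric acid (both are removed in steps 3 and 4).

**Step 1**
Reactants: 1 1,6-dibromohexane; 2 5-bromopentanoic acid (2 equiv)
Product: 5 hexadecanedioic acid, via hexane-1,6-diylbis(magnesium bromide) 3 (not isolated), via chloromagnesium 5-bromopentanoate 4 (not isolated)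
Conditions: Mg, THF, 50 °C (1 → 3); MeMgCl, THF, −20 °C (2 → 4); 3 + 4 (1 : 2), Li2CuCl4 (3 mol%), THF, −20 → 20 °C; then 2 M HCl
Reagents that add atoms: magnesium, [Mg] (Mg of 3 only, not in 5); methylmagnesium chloride, C[Mg]Cl (MgCl of 4 only, not in 5)
Why: Cu-catalysed Grignard–alkyl bromide cross-coupling (Kochi type), in which the primary C–MgBr ends of 3 displace the primary bromide of 4 much faster than they add to its magnesium carboxylate, so two C5 acid units are joined to the C6 unit to give the symmetric C16 diacid, and no stereocentre is involved.

**Step 2**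
Reactants: 5 hexadecanedioic acid (3 equiv, excess recovered); 6 dimethyl fumarate
Product: 8 dimethyl 2-(15-carboxypentadecanoyl)butanedioate, via 15-carboxypentadecanoyl radical 7 (not isolated)
Conditions: Ir[dF(CF3)ppy]2(dtbbpy)PF6 (1 mol%), PPh3 (1.3 equiv), 2,4,6-collidine (1 equiv), DMA, 450 nm LEDs, 25 °C
Reagents that add atoms: none
Why: Proposed new method: excited Ir(III) oxidises PPh3 to its radical cation, a carboxylate of 5 adds to give a phosphoranyl radical whose β-scission (P=O formation) releases the nucleophilic acyl radical 7, which adds to the electron-poor alkene of 6 (acyl-radical Giese addition) to form the C4–C5 bond before the α-ester radical is reduced by Ir(II) and protonated, the threefold excess of symmetric 5 keeping the reaction at mono-acylation; the closest known reaction type is the photoredox deoxygenative hydroacylation of alkenes with carboxylic acids and phosphines, and the new stereocentre (α to ketone and ester) is formed racemic and stays configurationally labile.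

**Step 3**
Reactants: 8 dimethyl 2-(15-carboxypentadecanoyl)butanedioate
Product: 10 methyl (2R,3RS)-2-(14-carboxytetradecyl)-5-oxooxolane-3-carboxylate, via dimethyl (2RS)-2-[(1R)-15-carboxy-1-hydroxypentadecyl]butanedioate 9 (not isolated)
Conditions: H2 (50 bar), RuBr2[(R)-BINAP] (1 mol%), MeOH, 50 °C; then TsOH·H2O (5 mol%), toluene, 60 °C
Reagents that add atoms: none
Why: Noyori asymmetric hydrogenation of a β-keto ester under dynamic kinetic resolution conditions, in which the (R)-BINAP–Ru hydride reduces the chelated ketone from one face to give the (R)-carbinol (C5) whichever way the rapidly epimerising α-centre is set, and acid then closes the γ-lactone onto the CH2CO2Me ester (5-exo-trig, loss of MeOH), leaving C4 as a cis/trans mixture.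

**Step 4**
Reactants: 10 methyl (2R,3RS)-2-(14-carboxytetradecyl)-5-oxooxolane-3-carboxylate
Product: 12 (2R,3S)-2-(14-carboxytetradecyl)-5-oxooxolane-3-carboxylic acid, via methyl (2R,3S)-2-(14-carboxytetradecyl)-5-oxooxolane-3-carboxylate 11 (not isolated)
Conditions: DBU (1.5 equiv), CH2Cl2, 25 °C; then 6 M HCl/1,4-dioxane, reflux
Reagents that add atoms: water, O
Why: Base-mediated epimerisation followed by acid ester hydrolysis, in which DBU equilibrates C4 through the ester enolate to the more stable trans-4,5-disubstituted lactone (ring opening of that enolate would be a disfavoured retro-5-endo-trig elimination) and aqueous HCl then hydrolyses the methyl ester without enolising C4, the γ-lactone staying closed in acid.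

**Step 5**
Reactants: 12 (2R,3S)-2-(14-carboxytetradecyl)-5-oxooxolane-3-carboxylic acid
Product: 13 (2R,3S,4RS)-2-(14-carboxytetradecyl)-5-oxooxolane-3,4-dicarboxylic acid
Conditions: MeOMgOCO2Me (2 M in DMF, excess), 135 °C, 60 h; then cold 6 M HCl
Reagents that add atoms: methyl magnesium carbonate (Stiles reagent), COC(=O)O[Mg]OC
Why: Stiles carboxylation, in which methyl magnesium carbonate carboxylates the lactone α-CH2 as its magnesium-chelated enolate–carboxylate while the carboxylate-bearing C4 and the chain α-CH2 are too weakly acidic to react, so C4 and C5 are untouched and the new C3 centre does not matter because it becomes sp2 in the next step.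

**Step 6**
Reactants: 13 (2R,3S,4RS)-2-(14-carboxytetradecyl)-5-oxooxolane-3,4-dicarboxylic acid
Product: 14 (2R,3S)-2-(14-carboxytetradecyl)-4-methylidene-5-oxooxolane-3-carboxylic acid
Conditions: 37% aq HCHO, PhNHMe, NaOAc, AcOH, 25 °C
Reagents that add atoms: formaldehyde, C=O
Why: Decarboxylative Mannich-type methylenation of a malonic half-acid, in which the iminium ion from HCHO and N-methylaniline alkylates C3 and loss of CO2 with elimination of the amine gives the exocyclic alkene under buffered acidic conditions that neither epimerise C4 nor move the double bond into the ring.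

**Compound list**

1 | 1,6-dibromohexane | BrCCCCCCBr | starting material
2 | 5-bromopentanoic acid | OC(=O)CCCCBr | starting material
3 | hexane-1,6-diylbis(magnesium bromide) | Br[Mg]CCCCCC[Mg]Br | intermediate (not isolated)
4 | chloromagnesium 5-bromopentanoate | BrCCCCC(=O)O[Mg]Cl | intermediate (not isolated)
5 | hexadecanedioic acid | OC(=O)CCCCCCCCCCCCCCC(=O)O | intermediate
6 | dimethyl fumarate (fumaric acid, both carboxyls protected as methyl esters) | COC(=O)/C=C/C(=O)OC | starting material
7 | 15-carboxypentadecanoyl radical | O=[C]CCCCCCCCCCCCCCC(=O)O | intermediate (not isolated)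
8 | dimethyl 2-(15-carboxypentadecanoyl)butanedioate (racemic) | COC(=O)CC(C(=O)OC)C(=O)CCCCCCCCCCCCCCC(=O)O | intermediate
9 | dimethyl (2RS)-2-[(1R)-15-carboxy-1-hydroxypentadecyl]butanedioate | COC(=O)CC(C(=O)OC)[C@H](O)CCCCCCCCCCCCCCC(=O)O | intermediate (not isolated)
10 | methyl (2R,3RS)-2-(14-carboxytetradecyl)-5-oxooxolane-3-carboxylate (cis/trans mixture) | C1C(=O)O[C@H](CCCCCCCCCCCCCCC(=O)O)C1C(=O)OC | intermediate
11 | methyl (2R,3S)-2-(14-carboxytetradecyl)-5-oxooxolane-3-carboxylate (trans) | C1C(=O)O[C@H](CCCCCCCCCCCCCCC(=O)O)[C@H]1C(=O)OC | intermediate (not isolated)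
12 | (2R,3S)-2-(14-carboxytetradecyl)-5-oxooxolane-3-carboxylic acid | C1C(=O)O[C@H](CCCCCCCCCCCCCCC(=O)O)[C@H]1C(=O)O | intermediate
13 | (2R,3S,4RS)-2-(14-carboxytetradecyl)-5-oxooxolane-3,4-dicarboxylic acid | OC(=O)C1C(=O)O[C@H](CCCCCCCCCCCCCCC(=O)O)[C@H]1C(=O)O | intermediate
14 | (2R,3S)-2-(14-carboxytetradecyl)-4-methylidene-5-oxooxolane-3-carboxylic acid (CNP0222442.1) | C=C1C(=O)O[C@H](CCCCCCCCCCCCCCC(=O)O)[C@H]1C(=O)O | target

**Step count and risk**

Total step count: 6. Longest linear sequence: 6 (1 → 5 → 8 → 10 → 12 → 13 → 14).

Three steps most likely to fail: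

Step 2 (key radical acylation). PPh3 may add to 6, the carboxylate may be oxidised directly, or 8 may be acylated a second time. The fallback makes the same acyl radical from a pre-activated acyl donor in a thermal chain reaction and not from the free acid by photoredox deoxygenation. It sets out from 5 (used in excess), one carboxyl of which is converted with N-(phenylseleno)phthalimide and PBu3 in CH2Cl2 into the mono-selenoester 16-oxo-16-(phenylselanyl)hexadecanoic acid F1. Slow addition of (Me3Si)3SiH and AIBN to F1 and 6 in benzene at 80 °C abstracts the PhSe group to give radical 7, which adds to 6, and the adduct radical takes hydrogen from the silane. The route is rejoined at 8.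

Step 3 (asymmetric hydrogenation). The enantioselectivity at C5 is unproven for this α-branched keto ester that also carries a free acid. The fallback replaces asymmetric catalysis by a resolution. It sets out from 8: NaBH4 in MeOH at −20 °C, then TsOH and then DBU give the racemic trans lactone ester methyl (2RS,3SR)-2-(14-carboxytetradecyl)-5-oxooxolane-3-carboxylate F2. A hydrolase chosen by screening for the (2R,3S)-ester (pig-liver esterase, horse-liver acetone powder or Candida rugosa lipase, pH 7.4 buffer, stopped near 45% conversion) hydrolyses that enantiomer and leaves methyl (2S,3R)-2-(14-carboxytetradecyl)-5-oxooxolane-3-carboxylate F3. The route is rejoined at 12, and step 4 is not needed.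

Step 5 (Stiles carboxylation). Sixty hours at 135 °C may give incomplete carboxylation, and the product may decarboxylate on work-up. The fallback introduces the methylene by formylation and deformylative methylenation. It sets out from 12: NaH (4.5 equiv) and ethyl formate in THF at 25 °C give, as its sodium salt, (2R,3S)-2-(14-carboxytetradecyl)-4-(hydroxymethylidene)-5-oxooxolane-3-carboxylic acid F4. Heating this salt with paraformaldehyde in THF gives aldol addition at C3 and loss of formate. The route is rejoined at 14, so 13 and step 6 are bypassed.

**Further compounds**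

F1 | step 2 | 16-oxo-16-(phenylselanyl)hexadecanoic acid | OC(=O)CCCCCCCCCCCCCCC(=O)[Se]c1ccccc1
F2 | step 3 | methyl (2RS,3SR)-2-(14-carboxytetradecyl)-5-oxooxolane-3-carboxylate (racemic trans, both enantiomers) | C1C(=O)O[C@H](CCCCCCCCCCCCCCC(=O)O)[C@H]1C(=O)OC.C1C(=O)O[C@@H](CCCCCCCCCCCCCCC(=O)O)[C@@H]1C(=O)OC
F3 | step 3 | methyl (2S,3R)-2-(14-carboxytetradecyl)-5-oxooxolane-3-carboxylate | C1C(=O)O[C@@H](CCCCCCCCCCCCCCC(=O)O)[C@@H]1C(=O)OC
F4 | step 5 | (2R,3S)-2-(14-carboxytetradecyl)-4-(hydroxymethylidene)-5-oxooxolane-3-carboxylic acid | OC=C1C(=O)O[C@H](CCCCCCCCCCCCCCC(=O)O)[C@H]1C(=O)O
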